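The slower of two routes takes electrophile into its dormant form, with a half-life of 20.6 min by the forward step alone, while coupling with nucleophile at its charged amount has a half-life of 0.744 min, much shorter.

the same everywhere: electrophile 0.20 M; nucleophile 0.200 M; time 4.0 h

| run | scavenger |
|---|---|
| summer | 0.170 M |
| dawn | 0.100 M |
| noon | 0.130 M |

    2 nucleophile → homo dimer (k1 = 0.0888 M⁻¹ min⁻¹)
    electrophile ⇌ dormant form (K2 = 7.8, k2 = 0.0337 min⁻¹)
    acid set free + scavenger → scavenged by-product (k3 = 22.6 M⁻¹ min⁻¹)
    nucleophile + acid set free ⇌ protonated nucleophile, settled at all times (K4 = 81.9 M⁻¹)
    nucleophile + acid set free ⇌ idle adduct, settled at all times (K5 = 6.20 M⁻¹)
    electrophile + nucleophile → acid set free + product (k6 = 4.66 M⁻¹ min⁻¹)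

* part of the electrophile that has reacted at the end, summer
* part of the electrophile that has reacted at the end, dawn
* part of the electrophile that has reacted at the end, noon
* what raising the concentration of scavenger from its lowest to its highest value here does to the part of the electrophile that has reacted (changes below 5 percentage points count as none) (it rises / no change / it falls)

- amounts and yields of acid set free count idle adduct too
- two of one species on the left: rate k times its square, two consumed each time
- what has gone from electrophile into another species counts as reacted, even if it can come back
- run time (summer): 4.0 h

Both half-lives, taken at the start, are shorter than the run, so as an estimate I let coupling finish inside the run and the dormant step come to balance. Coupled electrophile is gone for good. The uncoupled rest forms a pool of free electrophile and dormant form, and the dormant step can run both ways. At balance there are 7.8 parts dormant to each part free, so free electrophile is one part in one plus that constant: the balance share, 11.4% of the pool. The dormant form counts as reacted, so the answer turns on this share times the pool.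

To size the pool I treat coupling and the dormant step as a race. The charges are equal and coupling takes one of each, so in this race the share of electrophile that goes dormant leaves the same share of nucleophile over once free electrophile has gone. Coupling starts 27.7 times faster than the dormant step, and that ratio shrinks as nucleophile goes. Summed over the race, the dormant share times the starting ratio equals the natural log of one over that share, which gives 8.81% of the charge. I leave out the homo dimer, the way back and the acid's hold on nucleophile. The balance share of that pool leaves 1.00% free, so I commit to 99.0% reacted in each flask. That left part is below the 5 percentage points that counts as a change, so I say no change with scavenger.

The forecast gives 99.6%, 99% and 99.3% for summer, dawn and noon, where I have one figure for the three, and no change, holding that “Scavenger only changes how much nucleophile stays free to drain the dormant pool”.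

The simulation gives 99.4% for summer, 99.0% for dawn and 99.2% for noon, against my 99.0%, and no change, with a change of 0.4 points.

In summer at 4.00 h, 0.606% of the electrophile stands free beside 7.40% as dormant form, with 2.02% of the nucleophile's own charge still free. The balance share of that pool is 0.910%, more than the free electrophile found, so summer's free electrophile lies below balance.

In the neighbour of summer charged with 0.34 M of electrophile, nucleophile is the limiting reagent at 0.588 equiv. Coupling one for one takes 58.8% of the electrophile, and the balance share of the rest leaves 4.68% free, or 95.3% reacted. The computed neighbour gives 95.3% reacted, with 4.7% of its electrophile free and 0% of its nucleophile left. For dawn, the answer has moved by 5 points at 0.422 M of electrophile.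

All constants stand for no real mixture, and the outcome is calculated.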